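**Retrosynthetic overview**
1. Shanciol B (19) ⇐ tribenzyl ether 18 by hydrogenolysis.
2. 18 ⇐ intramolecular Diels–Alder / retro-Diels–Alder (Alder–Rickert) of the O-tethered 1-alkoxy-3-silyloxycyclohexa-1,3-diene–alkyne 15. The C8a–C4a and C6–C5 bonds form, ethene is lost, and ring A and the pyran ring close together.
3. 15 ⇐ vinylogous ester 14 ⇐ anti alcohol 12 + 3-chlorocyclohex-2-enone (O1–C8a bond).
4. 12 ⇐ α-benzyloxy aldehyde 8 + aryltitanium (C2 set by C3, Felkin–Anh); 8 ⇐ methyl (S)-glycidate (C3 bought) + alkyne 4.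
5. Ring order: rings B and D are bought; ring A and the pyran ring are formed last, in the same cycloaddition.

Assumption: methyl (S)-glycidate is taken as an inexpensive catalogue chiral starting material; conjugate bases made by simple deprotonation (acetylides, alkoxides, enolates) are not numbered separately from their parents.

The key cycloaddition (step 7) is designed by analogy to known Alder–Rickert chemistry; it has not been demonstrated on this substrate.

**Step 1**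
Reactants: 1 3-(benzyloxy)benzyl bromide; 2 1-(trimethylsilyl)propyne
Product: 4 1-(benzyloxy)-3-(but-3-yn-1-yl)benzene, via silylalkyne 3 (not isolated)
Conditions: 2, n-BuLi, THF, −78 °C; then 1, −78 → 0 °C; then K2CO3 (cat.), MeOH, rt
Reagents that add atoms: none
Why: Propargylic lithiation of the silylpropyne and SN2 alkylation by the benzylic bromide, followed by methanolytic C–Si cleavage, give the homopropargyl arene.

**Step 2**
Reactants: 4 1-(benzyloxy)-3-(but-3-yn-1-yl)benzene; 5 methyl (S)-glycidate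
Product: 6 methyl (2S)-7-[3-(benzyloxy)phenyl]-2-hydroxyhept-4-ynoate
Conditions: 4, n-BuLi, THF, −78 °C; BF3·OEt2; then 5, −78 °C
Reagents that add atoms: none
Why: Yamaguchi–Hirao alkynylation opens the BF3-activated epoxide by SN2 at the unsubstituted CH2, so the bought stereocentre (later C3) is untouched and stays S.

**Step 3**
Reactants: 6 methyl (2S)-7-[3-(benzyloxy)phenyl]-2-hydroxyhept-4-ynoate
Product: 7 methyl (2S)-2-(benzyloxy)-7-[3-(benzyloxy)phenyl]hept-4-ynoate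
Conditions: BnOC(=NH)CCl3, TfOH (cat.), CH2Cl2/cyclohexane, 0 °C → rt
Reagents that add atoms: benzyl 2,2,2-trichloroacetimidate, N=C(OCc1ccccc1)C(Cl)(Cl)Cl
Why: Acid-catalysed imidate O-benzylation protects the α-hydroxy ester without base, so the α-stereocentre is not epimerised.

**Step 4**
Reactants: 7 methyl (2S)-2-(benzyloxy)-7-[3-(benzyloxy)phenyl]hept-4-ynoate
Product: 8 (2S)-2-(benzyloxy)-7-[3-(benzyloxy)phenyl]hept-4-ynal
Conditions: DIBAL-H (1.05 equiv), CH2Cl2, −78 °C; Rochelle salt work-up; used crude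
Reagents that add atoms: none
Why: Partial DIBAL reduction of the α-alkoxy ester stops at the chelated aluminium hemiacetal at −78 °C and gives the aldehyde on work-up.

**Step 5**
Reactants: 8 (2S)-2-(benzyloxy)-7-[3-(benzyloxy)phenyl]hept-4-ynal; 9 1-(benzyloxy)-4-bromo-2-methoxybenzene
Product: 12 (1R,2S)-2-(benzyloxy)-1-[4-(benzyloxy)-3-methoxyphenyl]-7-[3-(benzyloxy)phenyl]hept-4-yn-1-ol, via aryllithium 10 (not isolated), via aryltitanium 11 (not isolated)
Conditions: 9, n-BuLi, THF, −78 °C; ClTi(OiPr)3, −78 → −40 °C; then 8, −78 → −20 °C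
Reagents that add atoms: none
Why: The non-chelating aryltitanium triisopropoxide adds to the α-benzyloxy aldehyde in the Felkin–Anh (non-chelation) mode, so the bought stereocentre sets the new carbinol centre (later C2) 1,2-anti, i.e. (1R,2S); the minor syn isomer is removed by chromatography.

**Step 6**
Reactants: 12 (1R,2S)-2-(benzyloxy)-1-[4-(benzyloxy)-3-methoxyphenyl]-7-[3-(benzyloxy)phenyl]hept-4-yn-1-ol; 13 3-chlorocyclohex-2-en-1-one
Product: 14 3-{[(1R,2S)-2-(benzyloxy)-1-[4-(benzyloxy)-3-methoxyphenyl]-7-[3-(benzyloxy)phenyl]hept-4-yn-1-yl]oxy}cyclohex-2-en-1-one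
Conditions: NaH, THF, 0 °C; then 13, 0 °C → rt
Reagents that add atoms: none
Why: Addition–elimination of the alkoxide on the β-chloroenone (vinylogous acyl substitution) makes the future O1–C8a bond without touching the C–O bond of the carbinol, so configuration is retained.

**Step 7**
Reactants: 14 3-{[(1R,2S)-2-(benzyloxy)-1-[4-(benzyloxy)-3-methoxyphenyl]-7-[3-(benzyloxy)phenyl]hept-4-yn-1-yl]oxy}cyclohex-2-en-1-one
Product: 18 (2R,3S)-3-(benzyloxy)-2-[4-(benzyloxy)-3-methoxyphenyl]-5-{2-[3-(benzyloxy)phenyl]ethyl}-7-methoxy-3,4-dihydro-2H-chromene, via silyloxydiene 15 (not isolated), via cycloadduct 16 (not isolated), via aryl silyl ether 17 (not isolated)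
Conditions: LDA, TMSCl, THF, −78 → 0 °C; solvent switch to PhMe (BHT, trace Et3N), 190 °C, sealed tube; then CsF, MeI, DMF, rt
Reagents that add atoms: iodomethane, CI (chlorotrimethylsilane, C[Si](C)(C)Cl, supplies the silyl group carried only by 15–17)
Why: Kinetic α′-enolisation and O-silylation (Stork–Danheiser regiochemistry) give an s-cis-locked, electron-rich diene that undergoes intramolecular Diels–Alder addition to the tethered alkyne and then retro-Diels–Alder loss of ethene (Alder–Rickert), which forms ring A and closes the pyran ring with O1 kept as the aryl ether, and CsF/MeI turns the aryl silyl ether into the 7-OMe group; no stereocentre is involved.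

**Step 8**
Reactants: 18 (2R,3S)-3-(benzyloxy)-2-[4-(benzyloxy)-3-methoxyphenyl]-5-{2-[3-(benzyloxy)phenyl]ethyl}-7-methoxy-3,4-dihydro-2H-chromene
Product: 19 Shanciol B
Conditions: H2 (1 atm), Pd(OH)2/C, EtOAc/MeOH, rt
Reagents that add atoms: none
Why: Catalytic hydrogenolysis removes the three benzyl ethers under neutral conditions that leave the cyclic benzylic C2–O1 bond of flavan-3-ols and both stereocentres intact.

**Compound list**
1 | 3-(benzyloxy)benzyl bromide | BrCc1cccc(OCc2ccccc2)c1 | starting material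
2 | 1-(trimethylsilyl)propyne | CC#C[Si](C)(C)C | starting material
3 | {4-[3-(benzyloxy)phenyl]but-1-yn-1-yl}trimethylsilane | C[Si](C)(C)C#CCCc1cccc(OCc2ccccc2)c1 | intermediate
4 | 1-(benzyloxy)-3-(but-3-yn-1-yl)benzene | C#CCCc1cccc(OCc2ccccc2)c1 | intermediate
5 | methyl (S)-glycidate, methyl (2S)-oxirane-2-carboxylate | COC(=O)[C@@H]1CO1 | starting material
6 | methyl (2S)-7-[3-(benzyloxy)phenyl]-2-hydroxyhept-4-ynoate | COC(=O)[C@@H](O)CC#CCCc1cccc(OCc2ccccc2)c1 | intermediate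
7 | methyl (2S)-2-(benzyloxy)-7-[3-(benzyloxy)phenyl]hept-4-ynoate | COC(=O)[C@@H](OCc1ccccc1)CC#CCCc1cccc(OCc2ccccc2)c1 | intermediate
8 | (2S)-2-(benzyloxy)-7-[3-(benzyloxy)phenyl]hept-4-ynal | O=C[C@@H](OCc1ccccc1)CC#CCCc1cccc(OCc2ccccc2)c1 | intermediate
9 | 1-(benzyloxy)-4-bromo-2-methoxybenzene | COc1cc(Br)ccc1OCc1ccccc1 | starting material
10 | [4-(benzyloxy)-3-methoxyphenyl]lithium | [Li]c1ccc(OCc2ccccc2)c(OC)c1 | intermediate
11 | [4-(benzyloxy)-3-methoxyphenyl]tri(propan-2-yloxy)titanium | CC(C)O[Ti](OC(C)C)(OC(C)C)c1ccc(OCc2ccccc2)c(OC)c1 | intermediate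
12 | (1R,2S)-2-(benzyloxy)-1-[4-(benzyloxy)-3-methoxyphenyl]-7-[3-(benzyloxy)phenyl]hept-4-yn-1-ol (anti) | O[C@H](c1ccc(OCc2ccccc2)c(OC)c1)[C@@H](OCc1ccccc1)CC#CCCc1cccc(OCc2ccccc2)c1 | intermediate
13 | 3-chlorocyclohex-2-en-1-one | O=C1C=C(Cl)CCC1 | starting material
14 | 3-{[(1R,2S)-2-(benzyloxy)-1-[4-(benzyloxy)-3-methoxyphenyl]-7-[3-(benzyloxy)phenyl]hept-4-yn-1-yl]oxy}cyclohex-2-en-1-one | O=C1C=C(O[C@H](c2ccc(OCc3ccccc3)c(OC)c2)[C@@H](OCc2ccccc2)CC#CCCc2cccc(OCc3ccccc3)c2)CCC1 | intermediate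
15 | 1-{[(1R,2S)-2-(benzyloxy)-1-[4-(benzyloxy)-3-methoxyphenyl]-7-[3-(benzyloxy)phenyl]hept-4-yn-1-yl]oxy}-3-[(trimethylsilyl)oxy]cyclohexa-1,3-diene | C[Si](C)(C)OC1=CCCC(O[C@H](c2ccc(OCc3ccccc3)c(OC)c2)[C@@H](OCc2ccccc2)CC#CCCc2cccc(OCc3ccccc3)c2)=C1 | intermediate
16 | bicyclo[2.2.2]octa-2,5-diene Diels–Alder adduct of 15 (C8a–C4a and C6–C5 bonds formed, pyran ring closed, CH2–CH2 bridge still present; C2 R and C3 S as in 12, bridgehead configuration fixed by the tether and not specified) | C[Si](C)(C)OC1=CC23CCC1C(CCc1cccc(OCc4ccccc4)c1)=C2C[C@H](OCc1ccccc1)[C@@H](c1ccc(OCc4ccccc4)c(OC)c1)O3 | intermediate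
17 | (2R,3S)-3-(benzyloxy)-2-[4-(benzyloxy)-3-methoxyphenyl]-5-{2-[3-(benzyloxy)phenyl]ethyl}-7-[(trimethylsilyl)oxy]-3,4-dihydro-2H-chromene | C[Si](C)(C)Oc1cc(CCc2cccc(OCc3ccccc3)c2)c2c(c1)O[C@H](c1ccc(OCc3ccccc3)c(OC)c1)[C@@H](OCc1ccccc1)C2 | intermediate
18 | (2R,3S)-3-(benzyloxy)-2-[4-(benzyloxy)-3-methoxyphenyl]-5-{2-[3-(benzyloxy)phenyl]ethyl}-7-methoxy-3,4-dihydro-2H-chromene | COc1cc(CCc2cccc(OCc3ccccc3)c2)c2c(c1)O[C@H](c1ccc(OCc3ccccc3)c(OC)c1)[C@@H](OCc1ccccc1)C2 | intermediate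
19 | Shanciol B, (2R,3S)-2-(4-hydroxy-3-methoxyphenyl)-5-[2-(3-hydroxyphenyl)ethyl]-7-methoxy-3,4-dihydro-2H-chromen-3-ol | COc1cc(CCc2cccc(O)c2)c2c(c1)O[C@H](c1ccc(O)c(OC)c1)[C@@H](O)C2 | target

**Totals and risks**
Total step count: 8. Longest linear sequence: 8 (steps 1–8; 5, 9 and 13 are bought).

Step 7 is the most likely to fail. The alkyne is unactivated, the diene terminus is fully substituted, and three operations are telescoped. The fallback changes the diene and the way ring A is aromatised, and sets out from 12. Conjugate addition of 12 to but-3-yn-2-one (CC(=O)C#C, cat. PMe3, CH2Cl2) gives the enone (E)-4-{[(1R,2S)-2-(benzyloxy)-1-[4-(benzyloxy)-3-methoxyphenyl]-7-[3-(benzyloxy)phenyl]hept-4-yn-1-yl]oxy}but-3-en-2-one F1. TBSOTf/Et3N converts it into the acyclic 1-alkoxy-3-silyloxybuta-1,3-diene F2. Heating (PhMe, 160 °C, trace Et3N) gives the cyclohexa-1,4-diene cycloadduct F3 by intramolecular Diels–Alder reaction. This is dehydrogenated in the same flask with DDQ/2,6-lutidine to the 7-(tert-butyldimethylsilyloxy)chromane F4. TBAF then MeI turns F4 into 18, where the route is rejoined. The known weak point of this fallback is acid-promoted loss of the tether oxygen from F3, hence the buffered oxidation.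

Step 5 is second. The α-benzyloxy aldehyde 8 can epimerise, and the anti selectivity rests on non-chelation control. The fallback replaces aldehyde addition by chelation-controlled ketone reduction and sets out from 7. Me(MeO)NH·HCl/iPrMgCl converts 7 into the Weinreb amide (2S)-2-(benzyloxy)-7-[3-(benzyloxy)phenyl]-N-methoxy-N-methylhept-4-ynamide F5. Aryllithium 10 (from 9) adds to give the ketone (2S)-2-(benzyloxy)-1-[4-(benzyloxy)-3-methoxyphenyl]-7-[3-(benzyloxy)phenyl]hept-4-yn-1-one F6. Zn(BH4)2 (Et2O, −20 °C) reduces the α-benzyloxy ketone through the zinc chelate to the anti alcohol 12, where the route is rejoined.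

Step 2 is third. The acetylide may attack the ester, or open the glycidate at the wrong carbon. The fallback uses a different chiral-pool epoxide with the oxidation level adjusted later, and sets out from 4. The lithium acetylide of 4 with BF3·OEt2 opens (S)-trityl glycidyl ether (C(c1ccccc1)(c1ccccc1)(c1ccccc1)OC[C@@H]1CO1) to the alcohol (2S)-7-[3-(benzyloxy)phenyl]-1-(triphenylmethoxy)hept-4-yn-2-ol F7. NaH/BnBr gives the benzyl ether 1-(benzyloxy)-3-[(6S)-6-(benzyloxy)-7-(triphenylmethoxy)hept-3-yn-1-yl]benzene F8. TsOH in MeOH removes the trityl group to give the primary alcohol (2S)-2-(benzyloxy)-7-[3-(benzyloxy)phenyl]hept-4-yn-1-ol F9. Dess–Martin oxidation of F9 gives aldehyde 8, where the route is rejoined.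

**Further compounds**
F1 | step 7 | (E)-4-{[(1R,2S)-2-(benzyloxy)-1-[4-(benzyloxy)-3-methoxyphenyl]-7-[3-(benzyloxy)phenyl]hept-4-yn-1-yl]oxy}but-3-en-2-one | CC(=O)/C=C/O[C@H](c1ccc(OCc2ccccc2)c(OC)c1)[C@@H](OCc1ccccc1)CC#CCCc1cccc(OCc2ccccc2)c1
F2 | step 7 | tert-butyl({(3E)-4-{[(1R,2S)-2-(benzyloxy)-1-[4-(benzyloxy)-3-methoxyphenyl]-7-[3-(benzyloxy)phenyl]hept-4-yn-1-yl]oxy}buta-1,3-dien-2-yl}oxy)dimethylsilane | C=C(O[Si](C)(C)C(C)(C)C)/C=C/O[C@H](c1ccc(OCc2ccccc2)c(OC)c1)[C@@H](OCc1ccccc1)CC#CCCc1cccc(OCc2ccccc2)c1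
F3 | step 7 | (2R,3S)-3-(benzyloxy)-2-[4-(benzyloxy)-3-methoxyphenyl]-5-{2-[3-(benzyloxy)phenyl]ethyl}-7-[(tert-butyldimethylsilyl)oxy]-3,4,6,8a-tetrahydro-2H-chromene (C8a not specified) | CC(C)(C)[Si](C)(C)OC1=CC2O[C@H](c3ccc(OCc4ccccc4)c(OC)c3)[C@@H](OCc3ccccc3)CC2=C(CCc2cccc(OCc3ccccc3)c2)C1
F4 | step 7 | (2R,3S)-3-(benzyloxy)-2-[4-(benzyloxy)-3-methoxyphenyl]-5-{2-[3-(benzyloxy)phenyl]ethyl}-7-[(tert-butyldimethylsilyl)oxy]-3,4-dihydro-2H-chromene | CC(C)(C)[Si](C)(C)Oc1cc(CCc2cccc(OCc3ccccc3)c2)c2c(c1)O[C@H](c1ccc(OCc3ccccc3)c(OC)c1)[C@@H](OCc1ccccc1)C2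
F5 | step 5 | (2S)-2-(benzyloxy)-7-[3-(benzyloxy)phenyl]-N-methoxy-N-methylhept-4-ynamide | CON(C)C(=O)[C@@H](OCc1ccccc1)CC#CCCc1cccc(OCc2ccccc2)c1
F6 | step 5 | (2S)-2-(benzyloxy)-1-[4-(benzyloxy)-3-methoxyphenyl]-7-[3-(benzyloxy)phenyl]hept-4-yn-1-one | O=C(c1ccc(OCc2ccccc2)c(OC)c1)[C@@H](OCc1ccccc1)CC#CCCc1cccc(OCc2ccccc2)c1
F7 | step 2 | (2S)-7-[3-(benzyloxy)phenyl]-1-(triphenylmethoxy)hept-4-yn-2-ol | C(c1ccccc1)(c1ccccc1)(c1ccccc1)OC[C@@H](O)CC#CCCc1cccc(OCc2ccccc2)c1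
F8 | step 2 | 1-(benzyloxy)-3-[(6S)-6-(benzyloxy)-7-(triphenylmethoxy)hept-3-yn-1-yl]benzene | C(c1ccccc1)(c1ccccc1)(c1ccccc1)OC[C@@H](OCc1ccccc1)CC#CCCc1cccc(OCc2ccccc2)c1
F9 | step 2 | (2S)-2-(benzyloxy)-7-[3-(benzyloxy)phenyl]hept-4-yn-1-ol | OC[C@@H](OCc1ccccc1)CC#CCCc1cccc(OCc2ccccc2)c1
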